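**Retrosynthetic overview**

1. The strategy rests on ring B (C1'–C6') of the 5-hydroxy-7-methoxyflavone unit: OMe on C4', C6 of the acacetin unit on the neighbouring C3', and the pyranone carbon C2 on C1', para to the OMe. This is the pattern of a 2-aryl-4-carboxycyclohex-2-enone whose ketone carbon becomes C4'.
2. The pyranone ring C of the methoxyflavone unit is opened by Baker–Venkataraman rearrangement and cyclodehydration to benzoic acid 18 and acetophenone 20; the three benzyl ethers come off last.
3. Arene 17 comes from cyclohexenone 16 (I2/MeOH), and 16 from a Robinson annulation of vinyl ketone 11 with methyl 3-oxopropanoate 13 (Michael addition forms C1'–C6', aldol condensation forms C2'=C3').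
4. The C6–C3' bond is not made by coupling: it is the C6–CH2 bond set by Claisen rearrangement of the 5-O-allyl ether of acacetin, and the allyl group is then turned into the vinyl ketone.
5. Ring order: acacetin rings (bought), then the central carbocycle (step 9, aromatized in step 10), then the pyranone of the second flavone (step 15).

Key step: step 9

Assumption: methyl 3-oxopropanoate does not keep and is freed from its dimethyl acetal just before use; the target has no stereocentre and its biaryl axis is taken as freely rotating.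

**Route**

Step 1
Reactants: 1 acacetin; 2 benzyl bromide
Product: 3 7-(benzyloxy)-5-hydroxy-2-(4-methoxyphenyl)chromen-4-one
Conditions: BnBr (1.1 equiv), K2CO3, acetone, reflux
Reagents that add atoms: benzyl bromide, BrCc1ccccc1
Why: Williamson etherification; the 7-OH is the more acidic phenol and the 5-OH is held in a hydrogen bond to the C4 carbonyl, so one equivalent of halide under weak base should alkylate O7 only.

Step 2
Reactants: 3 7-(benzyloxy)-5-hydroxy-2-(4-methoxyphenyl)chromen-4-one; 4 allyl bromide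
Product: 5 5-(allyloxy)-7-(benzyloxy)-2-(4-methoxyphenyl)chromen-4-one
Conditions: allyl bromide (3 equiv), K2CO3, DMF, 60 °C
Reagents that add atoms: allyl bromide, C=CCBr
Why: Williamson etherification under forcing conditions (excess reactive halide, dipolar solvent, heat), which should break the chelate of the 5-OH.

Step 3
Reactants: 5 5-(allyloxy)-7-(benzyloxy)-2-(4-methoxyphenyl)chromen-4-one
Product: 6 6-allyl-7-(benzyloxy)-5-hydroxy-2-(4-methoxyphenyl)chromen-4-one
Conditions: PhNEt2, 200 °C
Reagents that add atoms: none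
Why: Aromatic Claisen rearrangement; the only ortho carbon of O5 that carries hydrogen is C6 (the other is the ring-fusion carbon C4a), so the [3,3] shift should deliver the allyl group to C6 alone, and enolization restores the chelated 5-OH.

Step 4
Reactants: 6 6-allyl-7-(benzyloxy)-5-hydroxy-2-(4-methoxyphenyl)chromen-4-one; 2 benzyl bromide
Product: 7 6-allyl-5,7-bis(benzyloxy)-2-(4-methoxyphenyl)chromen-4-one
Conditions: BnBr (2 equiv), K2CO3, DMF, 80 °C
Reagents that add atoms: benzyl bromide, BrCc1ccccc1
Why: Williamson etherification of the chelated phenol under forcing conditions; the cap is needed because a free 5-OH would add to the aldehyde and the enone of the following steps.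

Step 5
Reactants: 7 6-allyl-5,7-bis(benzyloxy)-2-(4-methoxyphenyl)chromen-4-one
Product: 8 2-[5,7-bis(benzyloxy)-2-(4-methoxyphenyl)-4-oxochromen-6-yl]acetaldehyde
Conditions: OsO4 (cat.), NaIO4, 2,6-lutidine, dioxane/H2O 3:1, rt
Reagents that add atoms: OsO4, O=[Os](=O)(=O)=O (catalytic oxygen carrier); NaIO4, [Na+].[O-]I(=O)(=O)=O (terminal oxidant)
Why: Lemieux–Johnson oxidative cleavage; OsO4 should attack the electron-rich monosubstituted alkene far faster than the electron-poor, conjugated C2=C3 bond of the pyranone.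

Step 6
Reactants: 8 2-[5,7-bis(benzyloxy)-2-(4-methoxyphenyl)-4-oxochromen-6-yl]acetaldehyde; 9 vinylmagnesium bromide
Product: 10 racemic 1-[5,7-bis(benzyloxy)-2-(4-methoxyphenyl)-4-oxochromen-6-yl]but-3-en-2-ol
Conditions: CH2=CHMgBr (1.3 equiv), THF, −78 °C; sat. NH4Cl
Reagents that add atoms: vinylmagnesium bromide, C=C[Mg]Br
Why: Grignard 1,2-addition; at −78 °C the aldehyde should react well before the vinylogous-ester carbonyl of the flavone, and the carbinol centre forms without control as a racemate that is removed in step 7.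

Step 7
Reactants: 10 racemic 1-[5,7-bis(benzyloxy)-2-(4-methoxyphenyl)-4-oxochromen-6-yl]but-3-en-2-ol
Product: 11 1-[5,7-bis(benzyloxy)-2-(4-methoxyphenyl)-4-oxochromen-6-yl]but-3-en-2-one
Conditions: Dess–Martin periodinane, CH2Cl2, 0 °C to rt; used at once
Reagents that add atoms: none
Why: Dess–Martin oxidation of the allylic alcohol under neutral, non-basic conditions, which should spare the polymerization-prone vinyl ketone and its acidic benzylic methylene.

Step 8
Reactants: 12 methyl 3,3-dimethoxypropanoate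
Product: 13 methyl 3-oxopropanoate
Conditions: 2 M HCl (aq), THF, rt; CH2Cl2 extraction, used crude at once
Reagents that add atoms: water, O
Why: Acid-catalysed acetal hydrolysis; the formyl ester is taken on immediately because it self-condenses on standing.

Step 9
Reactants: 11 1-[5,7-bis(benzyloxy)-2-(4-methoxyphenyl)-4-oxochromen-6-yl]but-3-en-2-one; 13 methyl 3-oxopropanoate
Product: 16 racemic methyl 3-[5,7-bis(benzyloxy)-2-(4-methoxyphenyl)-4-oxochromen-6-yl]-4-oxocyclohex-2-ene-1-carboxylate, via keto aldehyde Michael adduct 14 (not isolated), via cyclic aldol adduct 15 (not isolated)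
Conditions: 13 (2 equiv), Et3N (0.2 equiv), CH2Cl2, 0 °C to rt, slow addition of 11; then piperidine, AcOH (0.3 equiv each), toluene, 70 °C, 4 Å MS
Reagents that add atoms: methyl 3-oxopropanoate, COC(=O)CC=O
Why: Et3N deprotonates formyl ester 13, by far the strongest carbon acid present, and its stabilized enolate adds in Michael fashion to the terminal carbon of the vinyl ketone to form C1'–C6' (14); piperidinium acetate then promotes intramolecular aldol addition of the benzylic enol (or enamine) carbon C3' to the formyl carbon C2' (15) and E1cB loss of water to the aryl-conjugated enone 16. The sequence is a Robinson annulation of the aldehyde-donor type, the kind that turns α-formyl esters or α-branched aldehydes and alkyl vinyl ketones into 4-substituted cyclohex-2-enones. The six-membered ring closes in the 6-(enolendo)-exo-trig mode, because the enol bond C3'=C4' lies inside the new ring and the aldehyde C=O outside it, a favoured class of enolate closure. C1' is the only stereocentre that persists; nothing controls it, it forms as a racemate (the carbinol and benzylic centres of 15 vanish on dehydration) and it is flattened in step 10. The step needs donor chemoselectivity (13 rather than the benzylic CH2 of a second molecule of 11, and mono- rather than bis-alkylation), which the large acidity gap, the excess of 13 and slow addition of 11 should secure, and a single direction of closure, which the substrate fixes because enolization toward C5' could only lead to a four-membered ring. Migration of the ring double bond toward the ester is harmless, since every such isomer converges on the same arene in step 10.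

Step 10
Reactants: 16 racemic methyl 3-[5,7-bis(benzyloxy)-2-(4-methoxyphenyl)-4-oxochromen-6-yl]-4-oxocyclohex-2-ene-1-carboxylate
Product: 17 methyl 3-[5,7-bis(benzyloxy)-2-(4-methoxyphenyl)-4-oxochromen-6-yl]-4-methoxybenzoate
Conditions: I2 (2.2 equiv), MeOH/THF, reflux
Reagents that add atoms: methanol, CO
Why: Iodine–methanol oxidative aromatization of a 4-oxocyclohex-2-ene-1-carboxylate; methanol should convert the ketone into the dienol methyl ether (the carbonyl oxygen leaves as water, so the ketone carbon becomes C4' and methanol supplies the whole methoxy group), and iodination followed by loss of HI, helped by the acidic C1'–H, gives the anisole and erases the C1' stereocentre.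

Step 11
Reactants: 17 methyl 3-[5,7-bis(benzyloxy)-2-(4-methoxyphenyl)-4-oxochromen-6-yl]-4-methoxybenzoate
Product: 18 3-[5,7-bis(benzyloxy)-2-(4-methoxyphenyl)-4-oxochromen-6-yl]-4-methoxybenzoic acid
Conditions: LiOH·H2O, THF/MeOH/H2O, 40 °C; then 1 M HCl
Reagents that add atoms: lithium hydroxide, [Li+].[OH-]
Why: Saponification of an unhindered methyl benzoate under conditions mild enough to leave the pyranone ring and the benzyl ethers intact.

Step 12
Reactants: 19 1-(2,6-dihydroxy-4-methoxyphenyl)ethanone; 2 benzyl bromide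
Product: 20 1-[2-(benzyloxy)-6-hydroxy-4-methoxyphenyl]ethanone
Conditions: BnBr (1.05 equiv), K2CO3, acetone, reflux
Reagents that add atoms: benzyl bromide, BrCc1ccccc1
Why: Williamson mono-etherification of a symmetric diphenol; after the first alkylation the remaining OH is locked in a chelate with the acetyl group, so the reaction should stop at the monoether.

Step 13
Reactants: 18 3-[5,7-bis(benzyloxy)-2-(4-methoxyphenyl)-4-oxochromen-6-yl]-4-methoxybenzoic acid; 20 1-[2-(benzyloxy)-6-hydroxy-4-methoxyphenyl]ethanone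
Product: 21 2-acetyl-3-(benzyloxy)-5-methoxyphenyl 3-[5,7-bis(benzyloxy)-2-(4-methoxyphenyl)-4-oxochromen-6-yl]-4-methoxybenzoate
Conditions: DCC, DMAP (cat.), CH2Cl2, rt
Reagents that add atoms: 1-[2-(benzyloxy)-6-hydroxy-4-methoxyphenyl]ethanone, CC(=O)c1c(O)cc(OC)cc1OCc1ccccc1
Why: Steglich esterification; the acylpyridinium formed with DMAP should acylate even the chelated ortho-acetyl phenol.

Step 14
Reactants: 21 2-acetyl-3-(benzyloxy)-5-methoxyphenyl 3-[5,7-bis(benzyloxy)-2-(4-methoxyphenyl)-4-oxochromen-6-yl]-4-methoxybenzoate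
Product: 22 1-[2-(benzyloxy)-6-hydroxy-4-methoxyphenyl]-3-{3-[5,7-bis(benzyloxy)-2-(4-methoxyphenyl)-4-oxochromen-6-yl]-4-methoxyphenyl}propane-1,3-dione
Conditions: KOtBu (3 equiv), THF, 0 °C to rt; then 1 M HCl
Reagents that add atoms: none
Why: Baker–Venkataraman rearrangement; the acetyl enolate attacks the neighbouring aryl ester through a six-membered transition state, and formation of the stabilized diketone enolate and phenoxide drives the O-to-C acyl shift.

Step 15
Reactants: 22 1-[2-(benzyloxy)-6-hydroxy-4-methoxyphenyl]-3-{3-[5,7-bis(benzyloxy)-2-(4-methoxyphenyl)-4-oxochromen-6-yl]-4-methoxyphenyl}propane-1,3-dione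
Product: 23 5,7-bis(benzyloxy)-6-{5-[5-(benzyloxy)-7-methoxy-4-oxochromen-2-yl]-2-methoxyphenyl}-2-(4-methoxyphenyl)chromen-4-one
Conditions: p-TsOH·H2O (cat.), toluene, 90 °C
Reagents that add atoms: none
Why: Acid-catalysed cyclodehydration of the 2-hydroxyaryl 1,3-diketone (hemiketal formation, then loss of water) to the 4-pyranone; any loss of a peri benzyl ether would not matter because all benzyl groups are removed next.

Step 16
Reactants: 23 5,7-bis(benzyloxy)-6-{5-[5-(benzyloxy)-7-methoxy-4-oxochromen-2-yl]-2-methoxyphenyl}-2-(4-methoxyphenyl)chromen-4-one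
Product: 24 CNP0281098.0, 5,7-dihydroxy-6-[5-(5-hydroxy-7-methoxy-4-oxochromen-2-yl)-2-methoxyphenyl]-2-(4-methoxyphenyl)chromen-4-one
Conditions: H2 (1 atm), 10% Pd/C, THF/MeOH, rt
Reagents that add atoms: none
Why: Catalytic hydrogenolysis of the three benzyl aryl ethers; the methyl ethers are inert and the conjugated C2=C3 bonds of the two pyranones should resist reduction at ambient pressure.

**Compound list**

1 | acacetin, 5,7-dihydroxy-2-(4-methoxyphenyl)chromen-4-one | COc1ccc(-c2cc(=O)c3c(O)cc(O)cc3o2)cc1 | starting material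
2 | benzyl bromide | BrCc1ccccc1 | starting material
3 | 7-(benzyloxy)-5-hydroxy-2-(4-methoxyphenyl)chromen-4-one | COc1ccc(-c2cc(=O)c3c(O)cc(OCc4ccccc4)cc3o2)cc1 | intermediate
4 | allyl bromide | C=CCBr | starting material
5 | 5-(allyloxy)-7-(benzyloxy)-2-(4-methoxyphenyl)chromen-4-one | COc1ccc(-c2cc(=O)c3c(OCC=C)cc(OCc4ccccc4)cc3o2)cc1 | intermediate
6 | 6-allyl-7-(benzyloxy)-5-hydroxy-2-(4-methoxyphenyl)chromen-4-one | COc1ccc(-c2cc(=O)c3c(O)c(CC=C)c(OCc4ccccc4)cc3o2)cc1 | intermediate
7 | 6-allyl-5,7-bis(benzyloxy)-2-(4-methoxyphenyl)chromen-4-one | COc1ccc(-c2cc(=O)c3c(OCc4ccccc4)c(CC=C)c(OCc4ccccc4)cc3o2)cc1 | intermediate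
8 | 2-[5,7-bis(benzyloxy)-2-(4-methoxyphenyl)-4-oxochromen-6-yl]acetaldehyde | COc1ccc(-c2cc(=O)c3c(OCc4ccccc4)c(CC=O)c(OCc4ccccc4)cc3o2)cc1 | intermediate
9 | vinylmagnesium bromide | C=C[Mg]Br | starting material
10 | racemic 1-[5,7-bis(benzyloxy)-2-(4-methoxyphenyl)-4-oxochromen-6-yl]but-3-en-2-ol | COc1ccc(-c2cc(=O)c3c(OCc4ccccc4)c(CC(O)C=C)c(OCc4ccccc4)cc3o2)cc1 | intermediate
11 | 1-[5,7-bis(benzyloxy)-2-(4-methoxyphenyl)-4-oxochromen-6-yl]but-3-en-2-one | COc1ccc(-c2cc(=O)c3c(OCc4ccccc4)c(CC(=O)C=C)c(OCc4ccccc4)cc3o2)cc1 | intermediate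
12 | methyl 3,3-dimethoxypropanoate | COC(=O)CC(OC)OC | starting material
13 | methyl 3-oxopropanoate | COC(=O)CC=O | intermediate
14 | racemic methyl 6-[5,7-bis(benzyloxy)-2-(4-methoxyphenyl)-4-oxochromen-6-yl]-2-formyl-5-oxohexanoate (Michael adduct, not isolated) | COC(=O)C(C=O)CCC(=O)Cc1c(OCc2ccccc2)cc2oc(-c3ccc(OC)cc3)cc(=O)c2c1OCc1ccccc1 | intermediate
15 | methyl 3-[5,7-bis(benzyloxy)-2-(4-methoxyphenyl)-4-oxochromen-6-yl]-2-hydroxy-4-oxocyclohexane-1-carboxylate (aldol adduct, mixture of racemic diastereomers, not isolated) | COC(=O)C1CCC(=O)C(c2c(OCc3ccccc3)cc3oc(-c4ccc(OC)cc4)cc(=O)c3c2OCc2ccccc2)C1O | intermediate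
16 | racemic methyl 3-[5,7-bis(benzyloxy)-2-(4-methoxyphenyl)-4-oxochromen-6-yl]-4-oxocyclohex-2-ene-1-carboxylate | COC(=O)C1C=C(c2c(OCc3ccccc3)cc3oc(-c4ccc(OC)cc4)cc(=O)c3c2OCc2ccccc2)C(=O)CC1 | intermediate
17 | methyl 3-[5,7-bis(benzyloxy)-2-(4-methoxyphenyl)-4-oxochromen-6-yl]-4-methoxybenzoate | COC(=O)c1ccc(OC)c(-c2c(OCc3ccccc3)cc3oc(-c4ccc(OC)cc4)cc(=O)c3c2OCc2ccccc2)c1 | intermediate
18 | 3-[5,7-bis(benzyloxy)-2-(4-methoxyphenyl)-4-oxochromen-6-yl]-4-methoxybenzoic acid | OC(=O)c1ccc(OC)c(-c2c(OCc3ccccc3)cc3oc(-c4ccc(OC)cc4)cc(=O)c3c2OCc2ccccc2)c1 | intermediate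
19 | 1-(2,6-dihydroxy-4-methoxyphenyl)ethanone | CC(=O)c1c(O)cc(OC)cc1O | starting material
20 | 1-[2-(benzyloxy)-6-hydroxy-4-methoxyphenyl]ethanone | CC(=O)c1c(O)cc(OC)cc1OCc1ccccc1 | intermediate
21 | 2-acetyl-3-(benzyloxy)-5-methoxyphenyl 3-[5,7-bis(benzyloxy)-2-(4-methoxyphenyl)-4-oxochromen-6-yl]-4-methoxybenzoate | CC(=O)c1c(OCc2ccccc2)cc(OC)cc1OC(=O)c1ccc(OC)c(-c2c(OCc3ccccc3)cc3oc(-c4ccc(OC)cc4)cc(=O)c3c2OCc2ccccc2)c1 | intermediate
22 | 1-[2-(benzyloxy)-6-hydroxy-4-methoxyphenyl]-3-{3-[5,7-bis(benzyloxy)-2-(4-methoxyphenyl)-4-oxochromen-6-yl]-4-methoxyphenyl}propane-1,3-dione | COc1cc(O)c(C(=O)CC(=O)c2ccc(OC)c(-c3c(OCc4ccccc4)cc4oc(-c5ccc(OC)cc5)cc(=O)c4c3OCc3ccccc3)c2)c(OCc2ccccc2)c1 | intermediate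
23 | 5,7-bis(benzyloxy)-6-{5-[5-(benzyloxy)-7-methoxy-4-oxochromen-2-yl]-2-methoxyphenyl}-2-(4-methoxyphenyl)chromen-4-one | COc1cc(OCc2ccccc2)c2c(=O)cc(-c3ccc(OC)c(-c4c(OCc5ccccc5)cc5oc(-c6ccc(OC)cc6)cc(=O)c5c4OCc4ccccc4)c3)oc2c1 | intermediate
24 | CNP0281098.0, 5,7-dihydroxy-6-[5-(5-hydroxy-7-methoxy-4-oxochromen-2-yl)-2-methoxyphenyl]-2-(4-methoxyphenyl)chromen-4-one | COc1ccc(-c2cc(=O)c3c(O)c(-c4cc(-c5cc(=O)c6c(O)cc(OC)cc6o5)ccc4OC)c(O)cc3o2)cc1 | target

**Step count**

Total: 16 steps. Longest linear sequence: 14 steps from acacetin (steps 1–7, 9–11, 13–16); steps 8 and 12 are side branches.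

**Steps most likely to fail**

Step 9 (Robinson annulation). The free formyl ester may condense with itself faster than it adds to 11. Adduct 14 may add to a second molecule of 11. The vinyl ketone may oligomerize through its own benzylic carbanion. The aldol closure may stall because the formyl group rests as its unreactive enol. The fallback gives up ring construction for a biaryl cross-coupling. It sets out from 3 and comes back at 17, replacing steps 2–10. Iodination ortho to the chelated 5-hydroxyl (I2, TlOAc, CH2Cl2, rt) should give 7-(benzyloxy)-5-hydroxy-6-iodo-2-(4-methoxyphenyl)chromen-4-one F1. Benzylation (BnBr, K2CO3, DMF, 80 °C) should give 5,7-bis(benzyloxy)-6-iodo-2-(4-methoxyphenyl)chromen-4-one F2. Suzuki–Miyaura coupling of F2 with [2-methoxy-5-(methoxycarbonyl)phenyl]boronic acid (Pd(OAc)2, SPhos, K3PO4, toluene/H2O, 90 °C) should then give 17.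

Step 10 (iodine–methanol aromatization). The HI that is released may cleave the peri 5-O-benzyl ether. Iodine may substitute the electron-rich ring A at C8. Ketal formation next to the bulky aryl group may be slower than oxidation, so that phenol and anisole form together. The fallback separates oxidation from etherification. It sets out from 16 and comes back at 17. Dehydrogenation with DDQ (1,4-dioxane, 80 °C), helped by the doubly activated C1'–H, should give methyl 3-[5,7-bis(benzyloxy)-2-(4-methoxyphenyl)-4-oxochromen-6-yl]-4-hydroxybenzoate F3. O-Methylation (MeI, K2CO3, acetone, reflux) should then give 17.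

Step 6 (vinyl Grignard addition). The basic reagent may deprotonate the hindered, enolizable arylacetaldehyde, returning 8 or its aldol products, or it may attack the pyranone of the flavone. The fallback replaces carbonyl addition and oxidation by an acyl cross-coupling. It sets out from 8 and comes back at 11, bypassing steps 6 and 7. Pinnick oxidation (NaClO2, NaH2PO4, 2-methyl-2-butene, t-BuOH/H2O) should give 2-[5,7-bis(benzyloxy)-2-(4-methoxyphenyl)-4-oxochromen-6-yl]acetic acid F4. Oxalyl chloride with catalytic DMF in CH2Cl2 should give 2-[5,7-bis(benzyloxy)-2-(4-methoxyphenyl)-4-oxochromen-6-yl]acetyl chloride F5. Stille acylation of tributyl(vinyl)stannane with F5 (Pd(PPh3)4, THF, 50 °C) should then give vinyl ketone 11.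

**Further compounds**

F1 | step 9 | 7-(benzyloxy)-5-hydroxy-6-iodo-2-(4-methoxyphenyl)chromen-4-one | COc1ccc(-c2cc(=O)c3c(O)c(I)c(OCc4ccccc4)cc3o2)cc1
F2 | step 9 | 5,7-bis(benzyloxy)-6-iodo-2-(4-methoxyphenyl)chromen-4-one | COc1ccc(-c2cc(=O)c3c(OCc4ccccc4)c(I)c(OCc4ccccc4)cc3o2)cc1
F3 | step 10 | methyl 3-[5,7-bis(benzyloxy)-2-(4-methoxyphenyl)-4-oxochromen-6-yl]-4-hydroxybenzoate | COC(=O)c1ccc(O)c(-c2c(OCc3ccccc3)cc3oc(-c4ccc(OC)cc4)cc(=O)c3c2OCc2ccccc2)c1
F4 | step 6 | 2-[5,7-bis(benzyloxy)-2-(4-methoxyphenyl)-4-oxochromen-6-yl]acetic acid | COc1ccc(-c2cc(=O)c3c(OCc4ccccc4)c(CC(=O)O)c(OCc4ccccc4)cc3o2)cc1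
F5 | step 6 | 2-[5,7-bis(benzyloxy)-2-(4-methoxyphenyl)-4-oxochromen-6-yl]acetyl chloride | COc1ccc(-c2cc(=O)c3c(OCc4ccccc4)c(CC(=O)Cl)c(OCc4ccccc4)cc3o2)cc1
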